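**Assumption:** the target has no stereocentre or other stereogenic element, so the given SMILES is the single compound to be made. The allenes on the way are used as racemates, because their axis is lost when the furan forms.

**Retrosynthetic overview**
1. Target ⇒ benzoyl chloride + a 5-(silylethynyl)furan that already carries the butynone arm at C3 (late C(sp)–C(O) bond by desilylative acylation).
2. Furan ⇒ an acyclic allenyl ynone + a bromo-ynone. The ring is closed through the O1–C2 bond (ketone oxygen onto the phenyl-bearing allene terminus), and the C3–alkynyl bond is made in the same palladium cycle.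
3. Allenyl ynone ⇒ an allenoate + a lithium silylacetylide; the allenoate ⇒ a stabilised phosphorane + phenylketene.
4. Bromo-ynone ⇒ a terminal ynone + NBS.
5. Ring order: both benzene rings are bought; the furan is the only ring made, in one event (step 4).

**Route**

Step 1
Reactants: 1 ethyl 2-(triphenylphosphoranylidene)propanoate; 2 phenylacetyl chloride
Product: 4 ethyl 2-methyl-4-phenylbuta-2,3-dienoate, via phenylketene 3 (not isolated)
Conditions: Et3N, CH2Cl2, 0 °C to rt (2 added slowly)
Reagents that add atoms: none
Why: Et3N dehydrochlorinates 2 to phenylketene, whose C=O undergoes Wittig olefination with the stabilised ylide 1 to give the racemic 2,4-disubstituted allenoate (ketene Wittig reaction, a standard allenoate synthesis).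

Step 2
Reactants: 4 ethyl 2-methyl-4-phenylbuta-2,3-dienoate; 5 ethynyltrimethylsilane
Product: 7 4-methyl-6-phenyl-1-(trimethylsilyl)hexa-4,5-dien-1-yn-3-one, via lithium (trimethylsilyl)acetylide 6 (not isolated)
Conditions: n-BuLi, THF, −78 °C; BF3·OEt2, −78 °C; then the ester, −78 °C; NH4Cl (aq) quench at −78 °C
Reagents that add atoms: none
Why: BF3-promoted acylation of a lithium acetylide by an ester (Yamaguchi-type ynone synthesis): the BF3-bound tetrahedral adduct survives at −78 °C, so no second addition occurs, and the hard alkynyl–boron nucleophile adds 1,2 and not to the allene.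

Step 3
Reactants: 8 but-3-yn-2-one
Product: 9 4-bromobut-3-yn-2-one
Conditions: NBS, AgNO3 (10 mol %), acetone, rt, dark; used at once as a toluene solution
Reagents that add atoms: N-bromosuccinimide, O=C1CCC(=O)N1Br
Why: Silver-catalysed electrophilic bromination of a terminal alkyne through the silver acetylide (NBS/AgNO3), a routine conversion for propiolates and terminal ynones.

Step 4
Reactants: 7 4-methyl-6-phenyl-1-(trimethylsilyl)hexa-4,5-dien-1-yn-3-one; 9 4-bromobut-3-yn-2-one
Product: 10 4-{4-methyl-2-phenyl-5-[(trimethylsilyl)ethynyl]furan-3-yl}but-3-yn-2-one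
Conditions: Pd2(dba)3 (2.5 mol %), tri(2-furyl)phosphine (10 mol %), K2CO3, toluene, 50 °C, slow addition of 9
Reagents that add atoms: none
Why: Proposed new method: zerovalent-palladium-catalysed cyclisation–alkynylation of a 1,2-allenyl ynone with a 1-bromoalkyne, in which oxidative addition of 9 gives an electrophilic alkynyl–palladium bromide (divalent palladium) that binds the distal allene C=C of 7, the ketone oxygen attacks the phenyl-bearing allene terminus anti to palladium (5-endo oxypalladation, forming O1–C2), carbonate removes the C2–H of the 2H-furanium to leave a 3-furyl(alkynyl)palladium species, and C(sp2)–C(sp) reductive elimination gives the C3-alkynyl furan and returns zerovalent palladium; the closest known reaction types are the zerovalent-palladium coupling–cyclisation of 1,2-allenyl ketones with aryl and alkenyl halides and the gold-catalysed cyclisation–alkynylation of allenyl ketones with alkynyl benziodoxolones.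

Step 5
Reactants: 10 4-{4-methyl-2-phenyl-5-[(trimethylsilyl)ethynyl]furan-3-yl}but-3-yn-2-one; 11 benzoyl chloride
Product: 12 Capillaridin A
Conditions: CuCl (20 mol %), 1,3-dimethyl-2-imidazolidinone, 80 °C, Ar
Reagents that add atoms: none
Why: Copper-catalysed desilylative acylation of an alkynylsilane: Si-to-Cu transmetalation gives a monovalent copper acetylide that is acylated by benzoyl chloride with release of Me3SiCl and CuCl, while the internal methyl ynone and the fully substituted furan have no reactive site under these neutral conditions.

**Compound list**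
1 | ethyl 2-(triphenylphosphoranylidene)propanoate | CCOC(=O)C(C)=P(c1ccccc1)(c1ccccc1)c1ccccc1 | starting material
2 | phenylacetyl chloride | O=C(Cl)Cc1ccccc1 | starting material
3 | phenylketene | O=C=Cc1ccccc1 | intermediate
4 | ethyl 2-methyl-4-phenylbuta-2,3-dienoate (racemic) | CCOC(=O)C(C)=C=Cc1ccccc1 | intermediate
5 | ethynyltrimethylsilane | C#C[Si](C)(C)C | starting material
6 | lithium (trimethylsilyl)acetylide | [Li]C#C[Si](C)(C)C | intermediate
7 | 4-methyl-6-phenyl-1-(trimethylsilyl)hexa-4,5-dien-1-yn-3-one (racemic) | C[Si](C)(C)C#CC(=O)C(C)=C=Cc1ccccc1 | intermediate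
8 | but-3-yn-2-one | CC(=O)C#C | starting material
9 | 4-bromobut-3-yn-2-one | CC(=O)C#CBr | intermediate
10 | 4-{4-methyl-2-phenyl-5-[(trimethylsilyl)ethynyl]furan-3-yl}but-3-yn-2-one | CC(=O)C#Cc1c(-c2ccccc2)oc(C#C[Si](C)(C)C)c1C | intermediate
11 | benzoyl chloride | O=C(Cl)c1ccccc1 | starting material
12 | Capillaridin A (3-[3-methyl-4-(3-oxobut-1-yn-1-yl)-5-phenylfuran-2-yl]-1-phenylprop-2-yn-1-one) | CC(=O)C#Cc1c(-c2ccccc2)oc(C#CC(=O)c2ccccc2)c1C | target

**Step count**
Total steps: 5. Longest linear sequence: 4 (steps 1, 2, 4, 5); step 3 is a one-step side branch.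

**Three steps most likely to fail**

Step 4 (the proposed new cyclisation–alkynylation). Likely failures are protonolysis of the furyl–palladium species to the C3–H furan, homocoupling or base-induced decay of 9, and phosphine addition to the ynones; the weakly nucleophilic phosphine and slow addition of 9 are chosen against these. The fallback uses known chemistry and sets out from 7. Cycloisomerisation with AuCl3 (2 mol %, CH2Cl2, rt) gives trimethyl[(3-methyl-5-phenylfuran-2-yl)ethynyl]silane F1. Iodination of its only free ring position (N-iodosuccinimide, MeCN, rt) gives [(4-iodo-3-methyl-5-phenylfuran-2-yl)ethynyl]trimethylsilane F2. Sonogashira coupling with but-3-yn-2-ol (PdCl2(PPh3)2, copper iodide CuI, Et3N, THF, rt) gives 4-{4-methyl-2-phenyl-5-[(trimethylsilyl)ethynyl]furan-3-yl}but-3-yn-2-ol F3. Oxidation with MnO2 (CH2Cl2, rt) then comes back to the route at 10. In this variant the ring C–O bond is closed first and the alkyne is attached afterwards, so 9 and step 3 are not needed.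

Step 2 (acetylide addition to the allenoate). Likely failures are conjugate addition to the allene or over-addition. The fallback sets out from 4 and replaces the polar addition by a catalytic acyl cross-coupling. Saponification (LiOH, THF/H2O, then dilute HCl) gives 2-methyl-4-phenylbuta-2,3-dienoic acid F4. Oxalyl chloride with catalytic DMF (CH2Cl2, 0 °C to rt) gives 2-methyl-4-phenylbuta-2,3-dienoyl chloride F5, which has no α-hydrogen and so cannot form a ketene. Acyl Sonogashira coupling with 5 (PdCl2(PPh3)2, copper iodide CuI, Et3N, THF, rt) comes back to the route at 7.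

Step 5 (copper-catalysed desilylative benzoylation). The likely failure is slow Si-to-Cu transfer on this electron-poor furyl alkyne, or decay of the ynone at 80 °C. The fallback sets out from 10 and goes through the free alkyne at room temperature. Buffered desilylation (TBAF, AcOH, THF, 0 °C; no methoxide, which would add to the ynone) gives 4-(5-ethynyl-4-methyl-2-phenylfuran-3-yl)but-3-yn-2-one F6. Acyl Sonogashira coupling with 11 (PdCl2(PPh3)2, copper iodide CuI, Et3N, THF, rt) comes back to the route at 12.

**Further compounds**
F1 | step 4 | trimethyl[(3-methyl-5-phenylfuran-2-yl)ethynyl]silane | C[Si](C)(C)C#Cc1oc(-c2ccccc2)cc1C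
F2 | step 4 | [(4-iodo-3-methyl-5-phenylfuran-2-yl)ethynyl]trimethylsilane | C[Si](C)(C)C#Cc1oc(-c2ccccc2)c(I)c1C
F3 | step 4 | 4-{4-methyl-2-phenyl-5-[(trimethylsilyl)ethynyl]furan-3-yl}but-3-yn-2-ol (racemic) | CC(O)C#Cc1c(-c2ccccc2)oc(C#C[Si](C)(C)C)c1C
F4 | step 2 | 2-methyl-4-phenylbuta-2,3-dienoic acid (racemic) | CC(=C=Cc1ccccc1)C(=O)O
F5 | step 2 | 2-methyl-4-phenylbuta-2,3-dienoyl chloride (racemic) | CC(=C=Cc1ccccc1)C(=O)Cl
F6 | step 5 | 4-(5-ethynyl-4-methyl-2-phenylfuran-3-yl)but-3-yn-2-one | CC(=O)C#Cc1c(-c2ccccc2)oc(C#C)c1C
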